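**Plan**

1. Locants used below (carotenoid style): ring C1 (CMe2), C2 (CH2), C3 (CHOH), C4=C5(Me), C6 (CH bearing the chain); chain C7=C8 onward to the aldehyde C8'.
2. Retrosynthesis: first cut C7=C8 (Julia–Kocienski) into a C10 ring sulfone and all-E C20 dialdehyde (crocetindial), which already holds every other chain double bond and methyl group. Then cut ring bonds C1–C2 and C5–C6 in a retro-[4+2] into (E)-2-silyloxypenta-1,3-diene (C2–C5) and 3-methylbut-2-enal (C1, C6, C7).
3. Enabling feature: in the cyclohexene ring the C3 oxygen is para and the C5 methyl ortho to C6, and the gem-dimethyl carbon C1 adjoins C6. This is the pattern a 2-oxy-4-methylbutadiene imprints on the C1=C6 bond of prenal; quaternary C1 also leaves C5 as the only site for later enone formation.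
4. Forward: diene (step 1), enantioselective Diels–Alder builds the only ring (step 2), then reduction, Saegusa–Ito enone, sulfide, ketone reduction, silylation and sulfone (steps 3–8). The chain is joined by mono-olefination of the dialdehyde (step 9), followed by desilylation (step 10).
5. Stereochemistry: C6 (R) comes from the catalyst-controlled face of the dienophile in step 2. C3 (S, cis to the chain) comes from the oxazaborolidine-controlled reduction in step 6. Seven E bonds come with the dialdehyde, and E-C7=C8 from step 9.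

Key step: step 2

Remark: all-E crocetindial is taken as a commercial carotenoid building block; the minor exo epimer at the methyl-bearing ring carbon of 5 and 6 is carried along, because that carbon becomes sp2 in step 4.

**Route**

Step 1
Reactants: 1 (E)-pent-3-en-2-one
Product: 3 (E)-2-(triisopropylsilyloxy)penta-1,3-diene, via lithium dienolate 2 (not isolated)
Conditions: LiN(iPr)2 (1.05 equiv), THF, −78 °C; then TIPSOTf, −78 to 0 °C
Reagents that add atoms: triisopropylsilyl trifluoromethanesulfonate, CC(C)[Si](C(C)C)(C(C)C)OS(=O)(=O)C(F)(F)F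
Why: Kinetic deprotonation of the enone at its acetyl methyl gives the cross-conjugated lithium dienolate, and O-silylation by the hard silyl triflate is the standard entry to 2-silyloxy-1,3-dienes; the E alkene is untouched and no stereocenter forms.

Step 2
Reactants: 3 (E)-2-(triisopropylsilyloxy)penta-1,3-diene (1.5 equiv); 4 3-methylbut-2-enal
Product: 5 (1S,2S)-2,6,6-trimethyl-4-[(triisopropylsilyl)oxy]cyclohex-3-ene-1-carbaldehyde
Conditions: 1-(2-methylphenyl)-3,3-diphenyltetrahydro-1H,3H-pyrrolo[1,2-c][1,3,2]oxazaborole (20 mol%, one enantiomer), HN(SO2CF3)2 (17 mol%), CH2Cl2, −78 to −20 °C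
Reagents that add atoms: none
Why: Proposed new method: the protonated oxazaborolidine binds the formyl oxygen of s-trans 4 (B–O coordination reinforced by a formyl C–H···O contact), lowers its LUMO and screens one face, and diene 3 then adds in a concerted but asynchronous normal-demand [4+2] cycloaddition in which the bond from the diene CH2 terminus to the β,β-dimethyl carbon runs ahead of the bond from the methyl-bearing terminus to the α-carbon. The closest known reaction types are the oxazaborolidinium-catalysed enantioselective Diels–Alder additions of 2-silyloxybuta-1,3-dienes to α,β-unsaturated aldehydes and the AlCl3-promoted Diels–Alder addition of penta-1,3-diene to mesityl oxide, which forms the same two ring bonds at a β,β-dimethyl dienophile in racemic form; a β,β-disubstituted acyclic enal has not been shown in the asymmetric version. The six-membered carbocycle closes by intermolecular [4+2] cycloaddition, both new σ bonds arising suprafacially on diene and dienophile. The formyl-bearing stereocenter is set by the catalyst, which must deliver the diene to the Si face of the α-carbon of 4 (the catalyst enantiomer that does so, giving (1S,2S)-5, is chosen by trial); the methyl-bearing center follows the endo preference but becomes sp2 in step 4, so endo/exo selectivity is not required. Regioselectivity is required and is secured because the 2-silyloxy and 4-methyl donors both make the CH2 terminus of 3 the nucleophilic end, which pairs with the electrophilic β-carbon (oxygen para, methyl ortho to the formyl-bearing carbon). Chemoselectivity for C=C over C=O addition (Mukaiyama aldol, hetero-Diels–Alder) is also required and is favoured by the bulky triisopropylsilyl group, which resists silyl transfer, and by keeping the acid substoichiometric to the oxazaborolidine.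

Step 3
Reactants: 5 (1S,2S)-2,6,6-trimethyl-4-[(triisopropylsilyl)oxy]cyclohex-3-ene-1-carbaldehyde (crude, used at once)
Product: 6 [(1S,2R)-2,6,6-trimethyl-4-[(triisopropylsilyl)oxy]cyclohex-3-en-1-yl]methanol
Conditions: NaBH4, EtOH/THF, −20 °C
Reagents that add atoms: none
Why: Chemoselective hydride reduction of the aldehyde at low temperature removes the acidity of the adjacent ring C–H before it can epimerise, and the triisopropylsilyl enol ether is inert to NaBH4; no new stereocenter forms.

Step 4
Reactants: 6 [(1S,2R)-2,6,6-trimethyl-4-[(triisopropylsilyl)oxy]cyclohex-3-en-1-yl]methanol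
Product: 7 (4R)-4-(hydroxymethyl)-3,5,5-trimethylcyclohex-2-en-1-one
Conditions: Pd(OAc)2 (1.1 equiv), MeCN/DMSO, 40 °C
Reagents that add atoms: none
Why: Saegusa–Ito oxidation: divalent palladium turns the silyl enol ether into a palladium enolate whose only β-hydrogen sits on the methyl-bearing carbon (the other α-carbon is flanked by the quaternary carbon), so β-hydride elimination can only give the desired trisubstituted enone; both epimers at the methyl-bearing carbon converge, and the chain-bearing stereocenter, now only γ to the carbonyl, should survive these neutral to weakly acidic conditions.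

Step 5
Reactants: 7 (4R)-4-(hydroxymethyl)-3,5,5-trimethylcyclohex-2-en-1-one
Product: 8 (4R)-3,5,5-trimethyl-4-{[(1-phenyl-1H-tetrazol-5-yl)sulfanyl]methyl}cyclohex-2-en-1-one
Conditions: PPh3, DIAD, THF, 0 °C to rt
Reagents that add atoms: 1-phenyl-1H-tetrazole-5-thiol, Sc1nnnn1-c1ccccc1
Why: Mitsunobu thioetherification of the primary alcohol with the acidic heteroaryl thiol is an SN2 reaction at a non-stereogenic CH2 under essentially neutral conditions, so the γ-stereocenter of the enone is not enolised.

Step 6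
Reactants: 8 (4R)-3,5,5-trimethyl-4-{[(1-phenyl-1H-tetrazol-5-yl)sulfanyl]methyl}cyclohex-2-en-1-one
Product: 9 (1S,4R)-3,5,5-trimethyl-4-{[(1-phenyl-1H-tetrazol-5-yl)sulfanyl]methyl}cyclohex-2-en-1-ol
Conditions: (R)-1-methyl-3,3-diphenyltetrahydro-1H,3H-pyrrolo[1,2-c][1,3,2]oxazaborole (20 mol%), BH3·SMe2, THF, −30 °C; MeOH quench, aqueous work-up
Reagents that add atoms: none
Why: Corey–Bakshi–Shibata 1,2-reduction of the enone: with the alkenyl side as the large group the (R)-catalyst should deliver hydride to the face that gives the (S)-carbinol, cis to the ring CH2S substituent; catalyst control is relied on because the intrinsic facial bias of this ring is expected to be small.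

Step 7
Reactants: 9 (1S,4R)-3,5,5-trimethyl-4-{[(1-phenyl-1H-tetrazol-5-yl)sulfanyl]methyl}cyclohex-2-en-1-ol
Product: 10 tert-butyl(dimethyl){[(1S,4R)-3,5,5-trimethyl-4-{[(1-phenyl-1H-tetrazol-5-yl)sulfanyl]methyl}cyclohex-2-en-1-yl]oxy}silane
Conditions: TBSCl, imidazole, DMF, rt
Reagents that add atoms: tert-butyldimethylsilyl chloride, CC(C)(C)[Si](C)(C)Cl
Why: Standard silylation of the secondary allylic alcohol masks the hydroxyl so that it neither directs epoxidation in step 8 nor consumes base in step 9; stereocenters are untouched.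

Step 8
Reactants: 10 tert-butyl(dimethyl){[(1S,4R)-3,5,5-trimethyl-4-{[(1-phenyl-1H-tetrazol-5-yl)sulfanyl]methyl}cyclohex-2-en-1-yl]oxy}silane
Product: 11 5-({[(1R,4S)-4-{[tert-butyl(dimethyl)silyl]oxy}-2,6,6-trimethylcyclohex-2-en-1-yl]methyl}sulfonyl)-1-phenyl-1H-tetrazole
Conditions: (NH4)6Mo7O24·4H2O (10 mol%), 30% aq. H2O2, EtOH, 0 °C to rt
Reagents that add atoms: hydrogen peroxide, OO
Why: Molybdate/peroxide oxidation of the heteroaryl sulfide to the sulfone is chemoselective over the trisubstituted alkene once the allylic hydroxyl is silylated; no stereocenter is touched.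

Step 9
Reactants: 11 5-({[(1R,4S)-4-{[tert-butyl(dimethyl)silyl]oxy}-2,6,6-trimethylcyclohex-2-en-1-yl]methyl}sulfonyl)-1-phenyl-1H-tetrazole; 12 crocetindial, (2E,4E,6E,8E,10E,12E,14E)-2,6,11,15-tetramethylhexadeca-2,4,6,8,10,12,14-heptaenedial (3 equiv)
Product: 14 (2E,4E,6E,8E,10E,12E,14E,16E)-17-[(1R,4S)-4-{[tert-butyl(dimethyl)silyl]oxy}-2,6,6-trimethylcyclohex-2-en-1-yl]-2,6,11,15-tetramethylheptadeca-2,4,6,8,10,12,14,16-octaenal, via potassium sulfonyl carbanion 13 (not isolated)
Conditions: KN(SiMe3)2 (1.05 equiv), THF, −78 °C; anion cannulated into 12 in THF, −78 °C to rt; argon, dim light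
Reagents that add atoms: none
Why: Julia–Kocienski olefination: the sulfonyl carbanion adds to one aldehyde of the dialdehyde, and Smiles rearrangement with loss of SO2 and the tetrazololate gives the alkene. E geometry is expected from the potassium/phenyltetrazolyl sulfone combination and from the severe strain of the Z isomer between the ring and the C9 methyl. Inverse addition to excess dialdehyde keeps the reaction at mono-olefination, and the ring stereocenters are not α to any carbonyl at this stage.

Step 10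
Reactants: 14 (2E,4E,6E,8E,10E,12E,14E,16E)-17-[(1R,4S)-4-{[tert-butyl(dimethyl)silyl]oxy}-2,6,6-trimethylcyclohex-2-en-1-yl]-2,6,11,15-tetramethylheptadeca-2,4,6,8,10,12,14,16-octaenal
Product: 15 (2E,4E,6E,8E,10E,12E,14E,16E)-17-[(1R,4S)-4-hydroxy-2,6,6-trimethylcyclohex-2-en-1-yl]-2,6,11,15-tetramethylheptadeca-2,4,6,8,10,12,14,16-octaenal
Conditions: Bu4NF, AcOH (1:1), THF, 0 °C to rt; argon, dim light
Reagents that add atoms: none
Why: Fluoride cleavage of the silyl ether, buffered with acetic acid, avoids both base-induced migration of the ring double bond into conjugation and acid-induced ionisation of the allylic alcohol, so both stereocenters and the polyene geometry should be retained.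

**Compound list**

1 | (E)-pent-3-en-2-one | C/C=C/C(C)=O | starting material
2 | lithium (E)-penta-1,3-dien-2-olate | [Li+].[O-]C(=C)/C=C/C | intermediate
3 | (E)-2-(triisopropylsilyloxy)penta-1,3-diene | C=C(O[Si](C(C)C)(C(C)C)C(C)C)/C=C/C | intermediate
4 | 3-methylbut-2-enal | CC(C)=CC=O | starting material
5 | (1S,2S)-2,6,6-trimethyl-4-[(triisopropylsilyl)oxy]cyclohex-3-ene-1-carbaldehyde (endo adduct, methyl cis to formyl) | C[C@H]1C=C(O[Si](C(C)C)(C(C)C)C(C)C)CC(C)(C)[C@H]1C=O | intermediate
6 | [(1S,2R)-2,6,6-trimethyl-4-[(triisopropylsilyl)oxy]cyclohex-3-en-1-yl]methanol | C[C@H]1C=C(O[Si](C(C)C)(C(C)C)C(C)C)CC(C)(C)[C@H]1CO | intermediate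
7 | (4R)-4-(hydroxymethyl)-3,5,5-trimethylcyclohex-2-en-1-one | CC1=CC(=O)CC(C)(C)[C@H]1CO | intermediate
8 | (4R)-3,5,5-trimethyl-4-{[(1-phenyl-1H-tetrazol-5-yl)sulfanyl]methyl}cyclohex-2-en-1-one | CC1=CC(=O)CC(C)(C)[C@H]1CSc1nnnn1-c1ccccc1 | intermediate
9 | (1S,4R)-3,5,5-trimethyl-4-{[(1-phenyl-1H-tetrazol-5-yl)sulfanyl]methyl}cyclohex-2-en-1-ol (hydroxyl cis to CH2S) | CC1=C[C@@H](O)CC(C)(C)[C@H]1CSc1nnnn1-c1ccccc1 | intermediate
10 | tert-butyl(dimethyl){[(1S,4R)-3,5,5-trimethyl-4-{[(1-phenyl-1H-tetrazol-5-yl)sulfanyl]methyl}cyclohex-2-en-1-yl]oxy}silane | CC1=C[C@@H](O[Si](C)(C)C(C)(C)C)CC(C)(C)[C@H]1CSc1nnnn1-c1ccccc1 | intermediate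
11 | 5-({[(1R,4S)-4-{[tert-butyl(dimethyl)silyl]oxy}-2,6,6-trimethylcyclohex-2-en-1-yl]methyl}sulfonyl)-1-phenyl-1H-tetrazole | CC1=C[C@@H](O[Si](C)(C)C(C)(C)C)CC(C)(C)[C@H]1CS(=O)(=O)c1nnnn1-c1ccccc1 | intermediate
12 | crocetindial, (2E,4E,6E,8E,10E,12E,14E)-2,6,11,15-tetramethylhexadeca-2,4,6,8,10,12,14-heptaenedial | O=C/C(C)=C/C=C/C(C)=C/C=C/C=C(C)/C=C/C=C(\C)C=O | starting material
13 | potassium salt of the α-sulfonyl carbanion of 11 | [K+].CC1=C[C@@H](O[Si](C)(C)C(C)(C)C)CC(C)(C)[C@H]1[CH-]S(=O)(=O)c1nnnn1-c1ccccc1 | intermediate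
14 | (2E,4E,6E,8E,10E,12E,14E,16E)-17-[(1R,4S)-4-{[tert-butyl(dimethyl)silyl]oxy}-2,6,6-trimethylcyclohex-2-en-1-yl]-2,6,11,15-tetramethylheptadeca-2,4,6,8,10,12,14,16-octaenal | CC1=C[C@@H](O[Si](C)(C)C(C)(C)C)CC(C)(C)[C@H]1/C=C/C(C)=C/C=C/C(C)=C/C=C/C=C(C)/C=C/C=C(\C)C=O | intermediate
15 | (2E,4E,6E,8E,10E,12E,14E,16E)-17-[(1R,4S)-4-hydroxy-2,6,6-trimethylcyclohex-2-en-1-yl]-2,6,11,15-tetramethylheptadeca-2,4,6,8,10,12,14,16-octaenal, i.e. (3S,6R)-3-hydroxy-8'-apo-ε-caroten-8'-al | CC1=C[C@@H](O)CC(C)(C)[C@H]1/C=C/C(C)=C/C=C/C(C)=C/C=C/C=C(C)/C=C/C=C(\C)C=O | target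

**Step count and risks**

Total step count: 10. Longest linear sequence: 10 steps (1 to 15); crocetindial 12 enters at step 9.

Steps most likely to fail:

Step 2 (proposed new method). Carbonyl addition of the silyl dienol ether to the activated aldehyde may outrun cycloaddition at the hindered β,β-dimethyl terminus, the diene may be protodesilylated, or the enantioface discrimination may be insufficient. Fallback in known chemistry, setting out from 3 and 4 and returning at 9: 3 and 4 are combined under an achiral aluminium Lewis acid (Me2AlCl, CH2Cl2, −78 to −20 °C), the racemic reaction type established for β,β-dimethyl enone dienophiles, to give racemic 2,6,6-trimethyl-4-[(triisopropylsilyl)oxy]cyclohex-3-ene-1-carbaldehyde F1. The conditions of steps 3, 4 and 5 convert it into the racemic alcohol F2, racemic 4-(hydroxymethyl)-3,5,5-trimethylcyclohex-2-en-1-one F3 and the racemic sulfide F4. Reduction of racemic F4 under the conditions of step 6 should set the carbinol carbon as S in both enantiomers, which turns the racemate into two separable diastereomers, 9 and its (1S,4S) trans isomer F5. Chromatography removes F5 and 9 re-enters at step 7.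

Step 9. The hindered β-branched sulfonyl anion may add sluggishly to the vinylogous, α-branched aldehyde; a second olefination of the product may compete; E-selectivity at the new bond may be incomplete; and the base may deprotonate the vinylogous positions of the polyenal. Fallback, setting out from 11 and returning at 14, by the stepwise C15 Wittig-salt strategy of carotenoid chemistry: 11 is united (KN(SiMe3)2, THF, −78 °C) with the small, monofunctional ethyl (E)-3-methyl-4-oxobut-2-enoate to give the C15 ester ethyl (2E,4E)-5-[(1R,4S)-4-{[tert-butyl(dimethyl)silyl]oxy}-2,6,6-trimethylcyclohex-2-en-1-yl]-3-methylpenta-2,4-dienoate F6. Reduction with i-Bu2AlH gives the allylic alcohol F7, and PPh3·HBr in CH2Cl2 gives the C15 phosphonium bromide F8. Wittig reaction (NaOMe, CH2Cl2/MeOH) with excess (2E,4E,6E)-2,7-dimethylocta-2,4,6-trienedial gives the C25 aldehyde F9. A second Wittig reaction with [(E)-4,4-dimethoxy-3-methylbut-2-en-1-yl]triphenylphosphonium chloride gives the C30 dimethyl acetal F10. Dilute aqueous oxalic acid followed by I2-catalysed Z to E equilibration then delivers 14.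

Step 6. Facial selectivity may be poor if the unknown bias of the ring opposes the catalyst or if the neopentyl-type CH2 blurs the large/small distinction, and borane may be held by the sulfur and nitrogen atoms. Fallback, setting out from 8 and returning at 9: 8 is reduced with LiBH(s-Bu)3 (THF, −78 °C), whose approach should be ruled by the axial methyl of the gem-dimethyl carbon and lead to the trans alcohol (1R,4R)-3,5,5-trimethyl-4-{[(1-phenyl-1H-tetrazol-5-yl)sulfanyl]methyl}cyclohex-2-en-1-ol F11. Mitsunobu inversion with 4-nitrobenzoic acid (PPh3, DIAD, THF) gives the cis 4-nitrobenzoate F12; this is SN2 at the carbinol carbon, SN2' being disfavoured because the far alkene carbon is fully substituted. K2CO3 in MeOH then releases 9.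

Further compounds

F1 | step 2 | racemic 2,6,6-trimethyl-4-[(triisopropylsilyl)oxy]cyclohex-3-ene-1-carbaldehyde (cis/trans mixture) | CC1C=C(O[Si](C(C)C)(C(C)C)C(C)C)CC(C)(C)C1C=O
F2 | step 2 | racemic [2,6,6-trimethyl-4-[(triisopropylsilyl)oxy]cyclohex-3-en-1-yl]methanol | CC1C=C(O[Si](C(C)C)(C(C)C)C(C)C)CC(C)(C)C1CO
F3 | step 2 | racemic 4-(hydroxymethyl)-3,5,5-trimethylcyclohex-2-en-1-one | CC1=CC(=O)CC(C)(C)C1CO
F4 | step 2 | racemic 3,5,5-trimethyl-4-{[(1-phenyl-1H-tetrazol-5-yl)sulfanyl]methyl}cyclohex-2-en-1-one | CC1=CC(=O)CC(C)(C)C1CSc1nnnn1-c1ccccc1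
F5 | step 2 | (1S,4S)-3,5,5-trimethyl-4-{[(1-phenyl-1H-tetrazol-5-yl)sulfanyl]methyl}cyclohex-2-en-1-ol | CC1=C[C@@H](O)CC(C)(C)[C@@H]1CSc1nnnn1-c1ccccc1
F6 | step 9 | ethyl (2E,4E)-5-[(1R,4S)-4-{[tert-butyl(dimethyl)silyl]oxy}-2,6,6-trimethylcyclohex-2-en-1-yl]-3-methylpenta-2,4-dienoate | CC1=C[C@@H](O[Si](C)(C)C(C)(C)C)CC(C)(C)[C@H]1/C=C/C(C)=C/C(=O)OCC
F7 | step 9 | (2E,4E)-5-[(1R,4S)-4-{[tert-butyl(dimethyl)silyl]oxy}-2,6,6-trimethylcyclohex-2-en-1-yl]-3-methylpenta-2,4-dien-1-ol | CC1=C[C@@H](O[Si](C)(C)C(C)(C)C)CC(C)(C)[C@H]1/C=C/C(C)=C/CO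
F8 | step 9 | [(2E,4E)-5-[(1R,4S)-4-{[tert-butyl(dimethyl)silyl]oxy}-2,6,6-trimethylcyclohex-2-en-1-yl]-3-methylpenta-2,4-dien-1-yl]triphenylphosphonium bromide | CC1=C[C@@H](O[Si](C)(C)C(C)(C)C)CC(C)(C)[C@H]1/C=C/C(C)=C/C[P+](c1ccccc1)(c1ccccc1)c1ccccc1.[Br-]
F9 | step 9 | (2E,4E,6E,8E,10E,12E)-13-[(1R,4S)-4-{[tert-butyl(dimethyl)silyl]oxy}-2,6,6-trimethylcyclohex-2-en-1-yl]-2,7,11-trimethyltrideca-2,4,6,8,10,12-hexaenal | CC1=C[C@@H](O[Si](C)(C)C(C)(C)C)CC(C)(C)[C@H]1/C=C/C(C)=C/C=C/C(C)=C/C=C/C=C(\C)C=O
F10 | step 9 | dimethyl acetal of 14 | CC1=C[C@@H](O[Si](C)(C)C(C)(C)C)CC(C)(C)[C@H]1/C=C/C(C)=C/C=C/C(C)=C/C=C/C=C(C)/C=C/C=C(\C)C(OC)OC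
F11 | step 6 | (1R,4R)-3,5,5-trimethyl-4-{[(1-phenyl-1H-tetrazol-5-yl)sulfanyl]methyl}cyclohex-2-en-1-ol | CC1=C[C@H](O)CC(C)(C)[C@H]1CSc1nnnn1-c1ccccc1
F12 | step 6 | (1S,4R)-3,5,5-trimethyl-4-{[(1-phenyl-1H-tetrazol-5-yl)sulfanyl]methyl}cyclohex-2-en-1-yl 4-nitrobenzoate | CC1=C[C@@H](OC(=O)c2ccc(cc2)[N+](=O)[O-])CC(C)(C)[C@H]1CSc1nnnn1-c1ccccc1
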